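The pitfall with the zeta run is to take logarithms of its substrate curve and call the slope a rate constant.

| setting | zeta | gamma | summer | autumn | dusk | spring |
|---|---|---|---|---|---|---|
| substrate | 10 mM | 42 mM | 21 mM | 21 mM | 21 mM | 21 mM |
| partner | 21 mM | 21 mM | 21.0 mM | 21.0 mM | 21.0 mM | 21.0 mM |
| temperature | 72 °C | 122 °C | 110 °C | 50 °C | 140 °C | 80 °C |
| remark | run made earlier | run made earlier |  |  |  |  |
| time |  |  | 3.0 min | 3.0 min | 3.0 min | 3.0 min |

zeta run (percent of the substrate charged)

| time / min | target / % | substrate / % |
|---|---|---|
| 1.00 | 25.4 | 74.5 |
| 3.00 | 47.0 | 50.1 |
| 5.00 | 57.1 | 38.1 |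
| 8.00 | 63.0 | 29.3 |
| 12.0 | 65.8 | 22.1 |
| 15.0 | 65.6 | 18.0 |

gamma run (percent of the substrate charged)

| time / s | target / % | substrate / % |
|---|---|---|
| 10.0 | 49.0 | 50.4 |
| 15.0 | 48.6 | 50.5 |
| 30.0 | 49.0 | 50.7 |
| 40.0 | 48.5 | 50.2 |
| 60.0 | 48.4 | 49.8 |
| 80.0 | 49.5 | 51.6 |

(scatter of a reading: 0.5 percentage points)

1. the best flask by amount of target, in percent of the substrate charged; "all alike" if 1.5 percentage points covers them all (summer / autumn / dusk / spring / all alike)
2. amount of target at the end, in percent of the substrate charged, summer
3. amount of target at the end, in percent of the substrate charged, autumn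
4. amount of target at the end, in percent of the substrate charged, dusk
5. amount of target at the end, in percent of the substrate charged, spring



Let a be the fraction of charged substrate left. In zeta, the slope of ln a falls from 0.198 /min early to 0.0684 /min late, so first order fails. If substrate instead goes by the square of its own amount (apparent second order), integrating gives a = 1/(1 + wt), and the reciprocal of a climbs steadily. It does: 0.327 /min early, 0.306 /min late. Over the whole zeta run, the clock rate w, the growth of that reciprocal per minute, reads 0.301 /min, and it should scale with the substrate charge.

But temperature? Gamma has stopped by its first reading, so it gives a floor, 5.90 /min. Per mM of charge, that is at least 4.67 times the zeta rate. A floor is thin, and partner's own effect goes unread, though w held steady in zeta while partner was being used. Spreading that factor geometrically over temperature, I get a rate of 0.321 /min for autumn and 2.04 /min for summer. That leaves 51.0% and 14.0% of their substrate.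

Yet consumed substrate is not target: zeta lost 20.0% of what it consumed. Taking that share off, I commit to 39.2% in autumn, 56.7% in spring and 68.8% in summer. Dusk reckons higher, at 75.1%, but I distrust it: gamma's substrate read 50.4% at its first reading and about the same at its last, 51.6%.

The forecast named dusk, with 84% for summer, 8% for autumn, 90% for dusk and 53% for spring, on the ground “so heat favours selectivity”.

The flasks give 73.1% in summer, 35.8% in autumn, 68.9% in dusk and 66.4% in spring, so the best is summer.

    substrate + partner → target, rate k1*[substrate]^2*[partner]^0.5 (k = 6.20 /M^1.5/s, Ea = 53.0 kJ/mol)
    partner + target → over-reaction product (k = 0.0420 /M/s, Ea = 74.0 kJ/mol)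
    (constants at 80 °C)

Summer's substrate at the end puts its clock at 1.86 /min, which is 2.94 times the zeta rate scaled to this charge. Run on to 30.0 min, that clock would leave 1.76% of the substrate, but summer keeps 12.7%, with partner down from 3.50% to 0%. Its target moves from 73.1% to just 74.7%, so summer is nearly at rest. Autumn is not: its clock, 0.187 /min, gives 15.1% at that time against the flask's 21.2%, and its target climbs from 35.8% to 75.9%.

Readings and results stem from a simulated flask for substances that don't exist, and the scatter is random.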